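**Retrosynthetic overview**
1. The target is the (3S)-isoflavanone. Rings A and B are bought as two benzaldehydes; ring C is the only ring made, and it is made last.
2. Key bond C3–C4: the ring A aldehyde carbon becomes a catalytic acyl anion (Breslow enaminol of a chiral triazolylidene) and adds 1,6 to a ring B para-quinone methide. Two electrophilic carbons are joined, ring C closes and C3 is set in the same event.
3. The quinone methide is released from a p-hydroxybenzyl sulfone. Its free 4'-OH and the 5'-(1,1-dimethylallyl) group both arise from Claisen rearrangement of a 4'-O-prenyl ether.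
4. O1–C2 and C2–C3: the ring A phenoxide opens a ring B styrene oxide (aldehyde plus sulfur ylide); the benzylic OH is then exchanged for the sulfone.
5. Order: O-prenylation → epoxidation/phenolysis → sulfonylation → Claisen → ring C closure.

Assumption: 4-hydroxy-2-methoxybenzaldehyde and 2,6-dihydroxy-4-methoxybenzaldehyde are taken as catalogue compounds, and the given SMILES is read as the (3S) enantiomer.

**Route**

Step 1
Reactants: 1 4-hydroxy-2-methoxybenzaldehyde; 2 1-bromo-3-methylbut-2-ene (prenyl bromide)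
Product: 3 2-methoxy-4-[(3-methylbut-2-en-1-yl)oxy]benzaldehyde
Conditions: K2CO3 (1.5 equiv), DMF, 23 °C
Reagents that add atoms: none
Why: Williamson ether synthesis, the para-phenoxide displacing the primary allylic bromide by SN2 at oxygen; no stereocenter is formed.

Step 2
Reactants: 3 2-methoxy-4-[(3-methylbut-2-en-1-yl)oxy]benzaldehyde; 4 2,6-dihydroxy-4-methoxybenzaldehyde
Product: 6 rac-2-hydroxy-6-(2-hydroxy-2-{2-methoxy-4-[(3-methylbut-2-en-1-yl)oxy]phenyl}ethoxy)-4-methoxybenzaldehyde, via aryl oxirane 5 (not isolated)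
Conditions: Me3SI (1.05 equiv), NaH (1.05 equiv), DMSO/THF, 0 → 23 °C, 2 h; then 4 (1.2 equiv), Cs2CO3 (0.2 equiv), 60 °C
Reagents that add atoms: trimethylsulfonium iodide, C[S+](C)C.[I-]
Why: Corey–Chaykovsky epoxidation followed, without isolating the silica-labile oxirane, by base-catalysed SN2 phenolysis at the unhindered terminal carbon (4 is symmetric, so mono-alkylation gives one isomer); the carbinol center is racemic and is erased later at the quinone methide stage.

Step 3
Reactants: 6 rac-2-hydroxy-6-(2-hydroxy-2-{2-methoxy-4-[(3-methylbut-2-en-1-yl)oxy]phenyl}ethoxy)-4-methoxybenzaldehyde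
Product: 7 rac-2-hydroxy-4-methoxy-6-(2-{2-methoxy-4-[(3-methylbut-2-en-1-yl)oxy]phenyl}-2-[(4-methylphenyl)sulfonyl]ethoxy)benzaldehyde
Conditions: p-TolSO2H (2 equiv), 4 Å MS, CH2Cl2, 0 → 23 °C
Reagents that add atoms: p-toluenesulfinic acid, Cc1ccc(cc1)S(=O)O
Why: SN1 sulfonylation of an electron-rich benzylic alcohol, the 2,4-dialkoxybenzylic cation being trapped at sulfur to give the thermodynamically stable sulfone; the new center is racemic and not carried into the target.

Step 4
Reactants: 7 rac-2-hydroxy-4-methoxy-6-(2-{2-methoxy-4-[(3-methylbut-2-en-1-yl)oxy]phenyl}-2-[(4-methylphenyl)sulfonyl]ethoxy)benzaldehyde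
Product: 9 rac-2-hydroxy-6-(2-[4-hydroxy-2-methoxy-5-(2-methylbut-3-en-2-yl)phenyl]-2-[(4-methylphenyl)sulfonyl]ethoxy)-4-methoxybenzaldehyde, via ortho-dienone 8 (not isolated)
Conditions: Eu(fod)3 [Eu(C10H10F7O2)3, tris(6,6,7,7,8,8,8-heptafluoro-2,2-dimethyloctane-3,5-dionato)europium] (10 mol %), CHCl3, 60 °C
Reagents that add atoms: none
Why: Lewis-acid-catalysed aromatic Claisen rearrangement ([3,3] shift, then rearomatisation) that delivers the reverse-prenyl group to C5', the open ortho position para to the methoxy group, not to C3' which is flanked by OMe, and frees the 4'-OH; no target stereocenter is involved.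

Step 5
Reactants: 9 rac-2-hydroxy-6-(2-[4-hydroxy-2-methoxy-5-(2-methylbut-3-en-2-yl)phenyl]-2-[(4-methylphenyl)sulfonyl]ethoxy)-4-methoxybenzaldehyde
Product: 11 (3S)-5-hydroxy-3-[4-hydroxy-2-methoxy-5-(2-methylbut-3-en-2-yl)phenyl]-7-methoxy-2,3-dihydro-4H-chromen-4-one, via para-quinone methide 10 (not isolated)
Conditions: cis-2-(pentafluorophenyl)-5a,10b-dihydro-4H,6H-indeno[2,1-b][1,2,4]triazolo[4,3-d][1,4]oxazin-2-ium tetrafluoroborate, (C18H11F5N3O)BF4 (20 mol %, used as whichever enantiomer delivers 11), Cs2CO3 (1.3 equiv), 4 Å MS, PhMe/CH2Cl2 4:1 (0.02 M), 0 °C; AcOH quench at 0 °C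
Reagents that add atoms: none
Why: Proposed new method: Cs2CO3 expels sulfinate from the p-hydroxybenzyl sulfone (1,6-elimination) to give the achiral para-quinone methide 10, while the chiral triazolylidene converts the tethered aldehyde into a Breslow enaminol (acyl anion equivalent) that adds 6-exo to the exocyclic quinone methide carbon in a vinylogous intramolecular Stetter reaction driven by rearomatisation, forming C3–C4 and ring C; attack on the Si face of that carbon gives (3S), which the indane wall of the appropriate catalyst enantiomer is expected to favour (both mirror-image salts are commercially available, and the sense is checked by chiral HPLC and CD); the closest known reactions are the asymmetric intramolecular Stetter synthesis of chroman-4-ones, carbene-catalysed acyl anion 1,6-additions to para-quinone methides and acyl anion additions to quinone methides generated in situ.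

**Compound list**
1 | 4-hydroxy-2-methoxybenzaldehyde | O=Cc1ccc(O)cc1OC | starting material
2 | 1-bromo-3-methylbut-2-ene (prenyl bromide) | CC(C)=CCBr | starting material
3 | 2-methoxy-4-[(3-methylbut-2-en-1-yl)oxy]benzaldehyde | O=Cc1ccc(OCC=C(C)C)cc1OC | intermediate
4 | 2,6-dihydroxy-4-methoxybenzaldehyde | O=Cc1c(O)cc(OC)cc1O | starting material
5 | rac-2-{2-methoxy-4-[(3-methylbut-2-en-1-yl)oxy]phenyl}oxirane (not isolated) | COc1cc(OCC=C(C)C)ccc1C1CO1 | intermediate
6 | rac-2-hydroxy-6-(2-hydroxy-2-{2-methoxy-4-[(3-methylbut-2-en-1-yl)oxy]phenyl}ethoxy)-4-methoxybenzaldehyde | O=Cc1c(O)cc(OC)cc1OCC(O)c1ccc(OCC=C(C)C)cc1OC | intermediate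
7 | rac-2-hydroxy-4-methoxy-6-(2-{2-methoxy-4-[(3-methylbut-2-en-1-yl)oxy]phenyl}-2-[(4-methylphenyl)sulfonyl]ethoxy)benzaldehyde | O=Cc1c(O)cc(OC)cc1OCC(c1ccc(OCC=C(C)C)cc1OC)S(=O)(=O)c1ccc(C)cc1 | intermediate
8 | 2-hydroxy-4-methoxy-6-{2-[6-methoxy-3-(2-methylbut-3-en-2-yl)-4-oxocyclohexa-1,5-dien-1-yl]-2-[(4-methylphenyl)sulfonyl]ethoxy}benzaldehyde, racemic diastereomer mixture (not isolated) | O=Cc1c(O)cc(OC)cc1OCC(C1=CC(C(C)(C)C=C)C(=O)C=C1OC)S(=O)(=O)c1ccc(C)cc1 | intermediate
9 | rac-2-hydroxy-6-(2-[4-hydroxy-2-methoxy-5-(2-methylbut-3-en-2-yl)phenyl]-2-[(4-methylphenyl)sulfonyl]ethoxy)-4-methoxybenzaldehyde | O=Cc1c(O)cc(OC)cc1OCC(c1cc(C(C)(C)C=C)c(O)cc1OC)S(=O)(=O)c1ccc(C)cc1 | intermediate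
10 | 2-hydroxy-4-methoxy-6-{(2E)-2-[2-methoxy-5-(2-methylbut-3-en-2-yl)-4-oxocyclohexa-2,5-dien-1-ylidene]ethoxy}benzaldehyde, drawn as the less hindered E isomer (not isolated) | O=Cc1c(O)cc(OC)cc1OC/C=C1\C=C(C(C)(C)C=C)C(=O)C=C1OC | intermediate
11 | (3S)-5-hydroxy-3-[4-hydroxy-2-methoxy-5-(2-methylbut-3-en-2-yl)phenyl]-7-methoxy-2,3-dihydro-4H-chromen-4-one | C=CC(C)(C)c1cc([C@H]2COc3cc(OC)cc(O)c3C2=O)c(OC)cc1O | target

**Step count and risks**
Total steps: 5 (step 2 is a telescoped two-stage operation). Longest linear sequence: 5 (1 → 3 → 6 → 7 → 9 → 11); 4 enters in step 2.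

The step most likely to fail is step 5. The aldehyde is di-ortho-oxygenated and carries an acidic ortho-OH, so under base it becomes a vinylogous carboxylate and the Breslow intermediate may form too slowly. The quinone methide can then tautomerise to the 4-vinylphenol enol ether or oligomerise, and the α-aryl ketone 11 can lose ee by enolisation or retro-oxa-Michael opening if left with base. The fallback masks the ring A phenol and sets out from 7. MOMCl and i-Pr2NEt in CH2Cl2 give the methoxymethyl ether of 7, F1. The Eu(fod)3 Claisen rearrangement then passes through the ortho-dienone F2 to the MOM-protected phenol sulfone F3. Cyclisation with the same triazolium salt (C18H11F5N3O)BF4 and Cs2CO3 runs through the MOM-protected para-quinone methide F4 to the (3S)-5-O-methoxymethyl isoflavanone F5. Brief treatment with 0.5 M HCl in MeOH at 0 °C cleaves the peri-carbonyl-assisted acetal and comes back to the route at 11.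

The second risk is step 2. The dialkoxy-substituted styrene oxide 5 is acid- and silica-labile, and its electron-rich aryl group can steer the phenoxide to the benzylic carbon. The fallback never makes an epoxide and lets a Michael acceptor fix the regiochemistry; it sets out from 3. NaBH4 in MeOH gives {2-methoxy-4-[(3-methylbut-2-en-1-yl)oxy]phenyl}methanol F6. p-TolSO2H in CH2Cl2 converts it into the benzyl sulfone F7. α-Methylenation (Mannich reaction with Me2NCH2NMe2 and Ac2O in DMF at 60 °C) gives the 1-aryl-1-sulfonylethene F8. Oxa-Michael addition of 4 (catalytic Cs2CO3, DMF, 23 °C) then puts the aryloxy group on the terminal carbon and comes back to the route at 7.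

The third risk is step 4. The trivalent europium Lewis acid may ionise the benzylic sulfone, or the freed p-hydroxybenzyl sulfone may lose sulfinate before it is wanted. The fallback runs the sigmatropic step before any leaving group is present and sets out from 6. A thermal, water-accelerated Claisen rearrangement (EtOH/H2O 4:1, 110 °C, sealed tube) passes through the ortho-dienone F9 to the p-hydroxybenzyl alcohol F10. This is sulfonylated with p-TolSO2H (1.5 equiv) in CH2Cl2/THF at 0 °C, which is easier here because the free para-OH assists ionisation, and the sequence comes back to the route at 9.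

**Further compounds**
F1 | step 5 | rac-2-(methoxymethoxy)-4-methoxy-6-(2-{2-methoxy-4-[(3-methylbut-2-en-1-yl)oxy]phenyl}-2-[(4-methylphenyl)sulfonyl]ethoxy)benzaldehyde | O=Cc1c(OCOC)cc(OC)cc1OCC(c1ccc(OCC=C(C)C)cc1OC)S(=O)(=O)c1ccc(C)cc1
F2 | step 5 | 2-(methoxymethoxy)-4-methoxy-6-{2-[6-methoxy-3-(2-methylbut-3-en-2-yl)-4-oxocyclohexa-1,5-dien-1-yl]-2-[(4-methylphenyl)sulfonyl]ethoxy}benzaldehyde, racemic diastereomer mixture | O=Cc1c(OCOC)cc(OC)cc1OCC(C1=CC(C(C)(C)C=C)C(=O)C=C1OC)S(=O)(=O)c1ccc(C)cc1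
F3 | step 5 | rac-2-(2-[4-hydroxy-2-methoxy-5-(2-methylbut-3-en-2-yl)phenyl]-2-[(4-methylphenyl)sulfonyl]ethoxy)-4-methoxy-6-(methoxymethoxy)benzaldehyde | O=Cc1c(OCOC)cc(OC)cc1OCC(c1cc(C(C)(C)C=C)c(O)cc1OC)S(=O)(=O)c1ccc(C)cc1
F4 | step 5 | 4-methoxy-2-{(2E)-2-[2-methoxy-5-(2-methylbut-3-en-2-yl)-4-oxocyclohexa-2,5-dien-1-ylidene]ethoxy}-6-(methoxymethoxy)benzaldehyde | O=Cc1c(OCOC)cc(OC)cc1OC/C=C1\C=C(C(C)(C)C=C)C(=O)C=C1OC
F5 | step 5 | (3S)-3-[4-hydroxy-2-methoxy-5-(2-methylbut-3-en-2-yl)phenyl]-7-methoxy-5-(methoxymethoxy)-2,3-dihydro-4H-chromen-4-one | C=CC(C)(C)c1cc([C@H]2COc3cc(OC)cc(OCOC)c3C2=O)c(OC)cc1O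
F6 | step 2 | {2-methoxy-4-[(3-methylbut-2-en-1-yl)oxy]phenyl}methanol | COc1cc(OCC=C(C)C)ccc1CO
F7 | step 2 | 2-methoxy-1-{[(4-methylphenyl)sulfonyl]methyl}-4-[(3-methylbut-2-en-1-yl)oxy]benzene | COc1cc(OCC=C(C)C)ccc1CS(=O)(=O)c1ccc(C)cc1
F8 | step 2 | 2-methoxy-1-{1-[(4-methylphenyl)sulfonyl]ethenyl}-4-[(3-methylbut-2-en-1-yl)oxy]benzene | COc1cc(OCC=C(C)C)ccc1C(=C)S(=O)(=O)c1ccc(C)cc1
F9 | step 4 | 2-hydroxy-6-{2-hydroxy-2-[6-methoxy-3-(2-methylbut-3-en-2-yl)-4-oxocyclohexa-1,5-dien-1-yl]ethoxy}-4-methoxybenzaldehyde, racemic diastereomer mixture | O=Cc1c(O)cc(OC)cc1OCC(O)C1=CC(C(C)(C)C=C)C(=O)C=C1OC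
F10 | step 4 | rac-2-hydroxy-6-{2-hydroxy-2-[4-hydroxy-2-methoxy-5-(2-methylbut-3-en-2-yl)phenyl]ethoxy}-4-methoxybenzaldehyde | O=Cc1c(O)cc(OC)cc1OCC(O)c1cc(C(C)(C)C=C)c(O)cc1OC
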